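The earlier runs and the new flask were computed from invented constants; noise was put on by code.

4 questions stand open on the same charges of J and D, and they turn on how the order of addition changes the E left at the end.

| setting | oak | elm | noon | dawn | spring |
|---|---|---|---|---|---|
| J | 0.10 M | 0.15 M | 0.10 M | 0.10 M | 0.10 M (fed, over 1.0 min) |
| D | 0.11 M | 0.11 M | 0.110 M (fed, over 1.0 min) | 0.110 M | 0.110 M |
| remark | run made earlier | run made earlier | all else is in the flask from the start; the feed brings no volume worth counting | everything together at the start | all else is in the flask from the start; the feed brings no volume worth counting |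
| time |  |  | 2.5 min | 2.5 min | 2.5 min |

oak run (percent of the J charged)

| time / min | E / % |
|---|---|
| 0.333 | 33.7 |
| 0.833 | 40.0 |
| 1.50 | 37.8 |
| 2.50 | 31.3 |

elm run (percent of the J charged)

| time / s | E / % |
|---|---|
| 10.0 | 22.4 |
| 20.0 | 29.1 |
| 30.0 | 31.7 |

(each reading ± 0.3 percentage points)

* the flask with the highest amount of E, in percent of the J charged ("all alike" if they lie within 1.5 percentage points) (noon / dawn / spring / all alike)
* final E, as a percentage of the J charged, in noon
* final E, as a percentage of the J charged, in dawn
* final E, as a percentage of the J charged, in spring



The ladder of clocks starts with the build-up of E. In the elm run, the gain from 20.0 s to 30.0 s is 0.388 of the gain from 10.0 s to 20.0 s, which reads as a time constant of about 10.6 s for the rise, shorter than the feed, though E is still rising at the last reading. Next comes the feed, 1.0 min. Slowest is the decline of E in the oak run, which keeps 0.782 of its peak reading by 2.50 min, a time scale of 6.80 min. So I take E to form at the ratio standing during a feed, with the decline on top.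

That ratio is r = c_J/c_D. Oak, at 0.909, reads highest at 40.0%; elm, at 1.36, ends its readings at 31.7%, and its shrinking gain, carried on, gives my estimate of a top near 33.3%. Read as a straight line in r, J spent per E formed (the inverse of a selectivity) climbs with a slope of 1.10, and this slope is the ratio penalty q; the line starts from 1.50 at r near zero. At that low end, the line gives a top of 66.7%; towards high r, its top sinks.

Noon starts at the high end and spring at the low end, so I join the ends with mean values. Taking the fed charge at its mean gives r of 1.82 for noon and 0.455 for spring. Their tops, times the oak decline, give 22.4% for noon and 39.1% for spring, against 31.3% for dawn, which repeats oak.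

The forecast differs. It gives 33% for noon, 31.3% for dawn and 27% for spring, so noon leads, and of spring it says that “feeding J keeps D in excess and J low”.

    2 J → G (k = 0.140 M⁻¹ s⁻¹)
    D + L → Q (k = 0.300 M⁻¹ s⁻¹)
    J + D → E (k = 0.370 M⁻¹ s⁻¹)
    D + E → Q (k = 0.0150 M⁻¹ s⁻¹)
    E ⇌ X (K = 2.10, k = 0.00520 s⁻¹)
    J + D → L (k = 0.0830 M⁻¹ s⁻¹)

Noon ends at 24.0%, dawn at 31.7% and spring at 37.4%, so spring leads. At 2.50 min, G stands at 48.7% in noon against 18.7% in spring. Over the feed, noon's mean c_J of 0.0477 M and mean c_D of 0.0374 M give r of 1.27. With q, that gives a top of 34.5%, and the oak decline brings it to 27.0%.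

A neighbour of noon charged with 0.040 M of J has r of 0.727, so q gives a top of 43.5% and, after the decline, 34.0%. Its computed E is 33.7%.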